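**Retrosynthetic overview**

1. Numbering: carbocycle C1 (bears C7), C2 (O-isovaleryl), C3 (C=O), C4 (C–CH3), C5, C6; chain C7 (oxirane carbon), C14 (its CH2), C8 (C=O), C9=C10, C11 (C–OOH); "top face" is the face of the C1–C7 bond. The strategy rests on C1 carrying the carboxyl-level carbon C7 while lying one atom (C6) from the C4(CH3)–C5 unit, which is an oxirane in the target and an alkene before it. C1–C6 is therefore the σ-bond of an ester-enolate Claisen rearrangement, and C7–C1–C2(O)–C3(O)–C4 is C1–C5 of 2-deoxy-D-ribose.
2. Key disconnection: cyclohexene acid 17 comes from the [3,3] ring contraction of the silyl ketene acetal of the methyl vinyl δ-lactone 14. Lactone 14 is made from the sugar 3,4-acetonide by two Grignard additions at sugar C5 (methyl first, then vinyl under chelation control) with lactonisation in the same flask.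
3. Side chain: C7 acid → chloromethyl ketone (C14) → Felkin–Anh addition of a prenyl dithiane anion (C8 acyl anion) → chlorohydrin. All carbanion chemistry is done while the ring diol is still an acetonide.
4. Ring: acetonide off, MnO2 at allylic C3, isovalerate at C2, Luche reduction, hydroxyl-directed epoxidation on the top face, oxidation back to the C3 ketone, then base closure of the C7–C14 oxirane.
5. Last step: Schenck ene reaction at C10=C11 gives the E-enone hydroperoxide. Ring order: carbocycle (step 8), C4–C5 oxirane (step 18), C7–C14 oxirane (step 20).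

Key step: step 8

Remark on the chemistry: the anomeric centre of 3 and the carbinol centre of 10 are carried as mixtures, because both are oxidised away.

**Route**

Step 1
Reactants: 1 2-deoxy-D-ribose; 2 2-methoxypropene
Product: 3 2-deoxy-3,4-O-isopropylidene-D-erythro-pentopyranose (lactol, both anomers)
Conditions: PPTS (cat.), DMF, 0 °C
Reagents that add atoms: 2-methoxypropene, COC(C)=C
Why: Kinetic acetonide formation (acid-catalysed transketalisation with an enol ether) should take the only cis-vicinal diol of the pyranose form, O3/O4, and creates no stereocentre.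

Step 2
Reactants: 3 lactol
Product: 4 2-deoxy-3,4-O-isopropylidene-D-erythro-pentono-1,5-lactone
Conditions: TEMPO (cat.), PhI(OAc)2, CH2Cl2, rt
Reagents that add atoms: none
Why: Oxoammonium (TEMPO) oxidation of a lactol to the lactone is a standard, near-neutral reaction that the acetonide should survive.

Step 3
Reactants: 4 lactone; 5 iodomethane
Product: 7 methyl 2-[(4S,5R)-5-(hydroxymethyl)-2,2-dimethyl-1,3-dioxolan-4-yl]acetate, via potassium carboxylate 6 (not isolated)
Conditions: KOH (1.0 equiv), MeOH/H2O, 0 °C; evaporate; MeI, DMF, rt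
Reagents that add atoms: potassium hydroxide, [K+].[OH-]; iodomethane, CI
Why: Saponification followed by SN2 O-alkylation of the carboxylate opens the lactone irreversibly to the hydroxy ester without touching either stereocentre.

Step 4
Reactants: 7 hydroxy ester
Product: 8 methyl 2-[(4S,5S)-5-formyl-2,2-dimethyl-1,3-dioxolan-4-yl]acetate
Conditions: Dess–Martin periodinane, pyridine, CH2Cl2, 0 °C
Reagents that add atoms: none
Why: Dess–Martin oxidation of the primary alcohol is non-basic, so the epimerisable α-alkoxy aldehyde on the cis-dioxolane should keep its configuration.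

Step 5
Reactants: 8 aldehyde; 9 methylmagnesium bromide
Product: 10 methyl 2-[(4S,5R)-5-(1-hydroxyethyl)-2,2-dimethyl-1,3-dioxolan-4-yl]acetate (both carbinol epimers)
Conditions: MeMgBr, THF, −78 °C; aq. NH4Cl at −78 °C
Reagents that add atoms: methylmagnesium bromide, C[Mg]Br
Why: Grignard addition to the aldehyde is much faster than to the methyl ester at −78 °C, and the new carbinol centre is removed in step 6, so its configuration is irrelevant.

Step 6
Reactants: 10 secondary alcohol
Product: 11 methyl 2-[(4S,5S)-5-acetyl-2,2-dimethyl-1,3-dioxolan-4-yl]acetate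
Conditions: Dess–Martin periodinane, pyridine, CH2Cl2, 0 °C to rt
Reagents that add atoms: none
Why: Dess–Martin oxidation converges both epimers of 10 on the methyl ketone under conditions that should not epimerise the α-alkoxy centre.

Step 7
Reactants: 11 methyl ketone; 12 vinylmagnesium bromide
Product: 14 (3S,4S,5S)-2-deoxy-3,4-O-isopropylidene-5-C-methyl-5-C-vinyl-D-erythro-pentono-1,5-lactone (vinyl cis to O3/O4), via bromomagnesium alkoxide 13 (not isolated)
Conditions: MgBr2·OEt2, CH2Cl2, −78 °C; CH2=CHMgBr (THF), −78 °C to rt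
Reagents that add atoms: vinylmagnesium bromide, C=C[Mg]Br
Why: Cram-chelate Grignard addition, with magnesium bridging the ketone oxygen and the α-dioxolane oxygen so that vinyl enters from the face of the α-hydrogen away from the dioxolane ring, should set the (5S) carbinol; the tertiary alkoxide then closes on the methyl ester by 6-exo-trig transesterification to the δ-lactone.

Step 8
Reactants: 14 methyl vinyl δ-lactone
Product: 17 (1R,2S,3R)-2,3-(isopropylidenedioxy)-4-methylcyclohex-4-ene-1-carboxylic acid, via silyl ketene acetal 15 (not isolated), via trimethylsilyl ester 16 (not isolated)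
Conditions: 14 and TMSCl/Et3N added to LiN(iPr)2, THF, −100 to −78 °C; PhMe, 105 °C; then H2O/THF
Reagents that add atoms: none
Why: LiN(iPr)2 deprotonates C1 of 14 in the presence of TMSCl, so the enolate is trapped at once as the cyclic O-silyl ketene acetal 15, whose C1=C7–O–C4–C5=C6 array undergoes a thermal suprafacial [3,3] shift that forms C1–C6 and breaks C4–O to give silyl ester 16, hydrolysed to 17 on work-up. The closest known reaction type is the Ireland–Claisen rearrangement of alkenyl-substituted lactone silyl ketene acetals to cycloalkene carboxylic acids. The cyclohexene is closed by the sigmatropic C–C bond formation itself, through a boat-like transition state shaped like a bicyclo[2.2.2]octene in which the lactone O–C7 bridge is exchanged for the C5–C6 bridge, so the ring alkene C4=C5 can only be cis. The one new stereocentre, C1, is set by chirality transfer from the tertiary carbinol C4: the vinyl group lies on the lactone face that carries the C2 and C3 oxygens, C6 must bond to that face of C1, and C7 therefore ends trans to C2–O, which is (1R). The step needs silylation to outrun E1cB loss of the C2 alkoxide, which the internal TMSCl quench at −100 °C is meant to secure, and it needs the vinyl group to reach the axial position of the boat, which the quaternary C4 allows because its other substituent is only a methyl group.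

Step 9
Reactants: 17 acid; 18 N,O-dimethylhydroxylamine hydrochloride
Product: 20 (1R,2S,3R)-N-methoxy-N-methyl-2,3-(isopropylidenedioxy)-4-methylcyclohex-4-ene-1-carboxamide, via acyl imidazole 19 (not isolated)
Conditions: CDI, CH2Cl2, rt; then MeNHOMe·HCl, rt
Reagents that add atoms: N,O-dimethylhydroxylamine hydrochloride, CNOC.Cl
Why: Carbonyldiimidazole activation and aminolysis (Weinreb amide formation) is mild enough to leave the acetonide and the C1 centre untouched.

Step 10
Reactants: 20 Weinreb amide; 21 chloroiodomethane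
Product: 24 2-chloro-1-[(1R,2S,3R)-2,3-(isopropylidenedioxy)-4-methylcyclohex-4-en-1-yl]ethan-1-one, via chloromethyllithium 22 (not isolated), via lithium hemiaminal adduct 23 (not isolated)
Conditions: ICH2Cl, MeLi·LiBr, THF, −78 °C; aq. NH4Cl
Reagents that add atoms: chloroiodomethane, ClCI
Why: Chloromethyllithium, formed by iodine–lithium exchange, adds once to the Weinreb amide because the chelated tetrahedral adduct is stable until quench (carbenoid homologation to an α-chloro ketone).

Step 11
Reactants: 25 1,3-dithiane; 26 1-bromo-3-methylbut-2-ene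
Product: 28 2-(3-methylbut-2-en-1-yl)-1,3-dithiane, via 2-lithio-1,3-dithiane 27 (not isolated)
Conditions: n-BuLi, THF, −30 °C; prenyl bromide, −78 °C to rt
Reagents that add atoms: 1-bromo-3-methylbut-2-ene, CC(C)=CCBr
Why: Corey–Seebach alkylation of the lithiated dithiane with a primary allylic bromide should proceed by SN2 at the CH2 terminus.

Step 12
Reactants: 24 chloromethyl ketone; 28 prenyl dithiane
Product: 30 (1S)-2-chloro-1-[(1R,2S,3R)-2,3-(isopropylidenedioxy)-4-methylcyclohex-4-en-1-yl]-1-[2-(3-methylbut-2-en-1-yl)-1,3-dithian-2-yl]ethan-1-ol (C7 carbinol), via lithiated dithiane 29 (not isolated)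
Conditions: 28, n-BuLi, THF, −30 °C; then 24, −78 °C; AcOH, −78 °C
Reagents that add atoms: none
Why: Corey–Seebach acyl-anion addition to an α-chloro ketone (Cornforth-type chlorohydrin synthesis) should follow the Felkin–Anh path, with C8 entering anti to the oxygen-bearing C2 branch of C1 and past C1–H, which gives the C7 configuration of the target, and the cold quench keeps the chlorohydrin open.

Step 13
Reactants: 30 chlorohydrin acetonide
Product: 31 (1S)-2-chloro-1-[(1R,2S,3R)-2,3-dihydroxy-4-methylcyclohex-4-en-1-yl]-1-[2-(3-methylbut-2-en-1-yl)-1,3-dithian-2-yl]ethan-1-ol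
Conditions: AcOH/H2O (4:1), 45 °C
Reagents that add atoms: none
Why: Acid-catalysed acetal hydrolysis is safe at this stage because the side chain holds a chlorohydrin and a dithiane and no oxirane.

Step 14
Reactants: 31 triol
Product: 32 (5R,6S)-5-[(1S)-2-chloro-1-hydroxy-1-[2-(3-methylbut-2-en-1-yl)-1,3-dithian-2-yl]ethyl]-6-hydroxy-2-methylcyclohex-2-en-1-one
Conditions: MnO2, CH2Cl2, rt
Reagents that add atoms: none
Why: MnO2 allylic oxidation should take only the allylic C3 hydroxyl, which differentiates the two ring hydroxyls and leaves C2–OH as the only acylable one.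

Step 15
Reactants: 32 hydroxy enone; 33 3-methylbutanoic anhydride
Product: 34 (1S,6R)-6-[(1S)-2-chloro-1-hydroxy-1-[2-(3-methylbut-2-en-1-yl)-1,3-dithian-2-yl]ethyl]-3-methyl-2-oxocyclohex-3-en-1-yl 3-methylbutanoate
Conditions: (i-PrCH2CO)2O, DMAP (cat.), pyridine, CH2Cl2, 0 °C
Reagents that add atoms: 3-methylbutanoic anhydride, CC(C)CC(=O)OC(=O)CC(C)C
Why: DMAP-catalysed acylation should take the secondary C2 hydroxyl and leave the hindered tertiary C7 hydroxyl free.

Step 16
Reactants: 34 acyloxy enone
Product: 35 allylic alcohol: as 34 but with C3 reduced to the (3S) alcohol, C3–OH on the top face (cis to the C1 side chain, trans to the C2 ester)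
Conditions: NaBH4, CeCl3·7H2O, MeOH, −78 °C
Reagents that add atoms: none
Why: Luche 1,2-reduction with axial hydride delivery should give the pseudo-equatorial C3 alcohol on the top face (the selectivity of carvone to cis-carveol), while the dithiane keeps C8 out of reach of the hydride.

Step 17
Reactants: 35 dithiane allylic alcohol
Product: 36 (1S,2S,6R)-6-[(2S)-1-chloro-2-hydroxy-6-methyl-3-oxohept-5-en-2-yl]-2-hydroxy-3-methylcyclohex-3-en-1-yl 3-methylbutanoate
Conditions: PhI(OCOCF3)2, NaHCO3, MeCN/H2O (9:1), 0 °C
Reagents that add atoms: water, O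
Why: Oxidative dithioacetal hydrolysis with a hypervalent iodine reagent is sulfur-selective and fast, and it is placed before the peroxide step because a dithiane would not survive the epoxidation.

Step 18
Reactants: 36 allylic alcohol
Product: 37 epoxy alcohol: as 36 but with the C4–C5 oxirane on the top face, syn to C3–OH and to the C1 side chain
Conditions: VO(acac)2 (cat.), t-BuOOH, CH2Cl2, 0 °C
Reagents that add atoms: tert-butyl hydroperoxide, CC(C)(C)OO
Why: Vanadium-catalysed hydroxyl-directed epoxidation delivers oxygen syn to the allylic C3–OH, which sets C4 and C5 on the top face, and it should ignore the remote prenyl alkene.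

Step 19
Reactants: 37 epoxy alcohol
Product: 38 epoxy ketone chlorohydrin: as 37 but with C3 oxidised to the ketone; (1R,2S,4S,5S,7S)
Conditions: Dess–Martin periodinane, pyridine, CH2Cl2, 0 °C to rt
Reagents that add atoms: none
Why: Buffered Dess–Martin oxidation of the secondary alcohol gives the α,β-epoxy ketone and cannot touch the tertiary C7 hydroxyl.

Step 20
Reactants: 38 chlorohydrin
Product: 39 (1R,2S,4S,5S,7R)-bis-oxirane prenyl ketone: C7–C14 oxirane closed, C8 ketone carrying CH2–CH=C(CH3)2
Conditions: K2CO3, MeCN, 0 °C to rt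
Reagents that add atoms: none
Why: Intramolecular Williamson closure (3-exo-tet) of the acidified α-ketol hydroxyl onto C14 displaces chloride without touching any bond of C7, and the trans C1/C2 arrangement next to the C3 ketone is the stable one, so mild carbonate should not erode it.

Step 21
Reactants: 39 prenyl ketone
Product: 40 target, (1R,2S,4S,5S,7R), E-enone with C11 hydroperoxide
Conditions: O2, tetraphenylporphyrin (cat.), visible light, CH2Cl2, 0 °C
Reagents that add atoms: dioxygen, O=O
Why: Schenck ene reaction of singlet oxygen at the trisubstituted C10=C11 alkene, bonding at C11 with abstraction of the doubly activated C9 hydrogen, should move the double bond into conjugation as the E-enone and give the tertiary hydroperoxide without a new stereocentre.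

**Compound list**

1 | 2-deoxy-D-ribose (open-chain form) | C(C=O)[C@@H]([C@@H](CO)O)O | starting material
2 | 2-methoxypropene | COC(C)=C | starting material
3 | 2-deoxy-3,4-O-isopropylidene-D-erythro-pentopyranose (lactol, both anomers) | CC1(C)O[C@@H]2[C@H](O1)COC(O)C2 | intermediate
4 | 2-deoxy-3,4-O-isopropylidene-D-erythro-pentono-1,5-lactone | CC1(C)O[C@@H]2[C@H](O1)COC(=O)C2 | intermediate
5 | iodomethane | CI | starting material
6 | potassium 2-deoxy-3,4-O-isopropylidene-D-erythro-pentonate | [K+].[O-]C(=O)C[C@@H]1OC(C)(C)O[C@@H]1CO | intermediate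
7 | methyl 2-[(4S,5R)-5-(hydroxymethyl)-2,2-dimethyl-1,3-dioxolan-4-yl]acetate | COC(=O)C[C@@H]1OC(C)(C)O[C@@H]1CO | intermediate
8 | methyl 2-[(4S,5S)-5-formyl-2,2-dimethyl-1,3-dioxolan-4-yl]acetate | COC(=O)C[C@@H]1OC(C)(C)O[C@@H]1C=O | intermediate
9 | methylmagnesium bromide | C[Mg]Br | starting material
10 | methyl 2-[(4S,5R)-5-(1-hydroxyethyl)-2,2-dimethyl-1,3-dioxolan-4-yl]acetate (both carbinol epimers) | COC(=O)C[C@@H]1OC(C)(C)O[C@@H]1C(C)O | intermediate
11 | methyl 2-[(4S,5S)-5-acetyl-2,2-dimethyl-1,3-dioxolan-4-yl]acetate | COC(=O)C[C@@H]1OC(C)(C)O[C@@H]1C(C)=O | intermediate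
12 | vinylmagnesium bromide | C=C[Mg]Br | starting material
13 | bromomagnesium alkoxide of methyl 2-[(4S,5S)-5-[(2S)-2-hydroxybut-3-en-2-yl]-2,2-dimethyl-1,3-dioxolan-4-yl]acetate | COC(=O)C[C@@H]1OC(C)(C)O[C@@H]1[C@](C)(C=C)O[Mg]Br | intermediate
14 | (3S,4S,5S)-2-deoxy-3,4-O-isopropylidene-5-C-methyl-5-C-vinyl-D-erythro-pentono-1,5-lactone; vinyl cis to O3 and O4 on the lactone ring | CC1(C)O[C@@H]2[C@H](O1)[C@](C)(C=C)OC(=O)C2 | intermediate
15 | O-trimethylsilyl ketene acetal of 14 (endocyclic C1=C7) | CC1(C)O[C@@H]2[C@H](O1)[C@](C)(C=C)OC(O[Si](C)(C)C)=C2 | intermediate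
16 | trimethylsilyl (1R,2S,3R)-2,3-(isopropylidenedioxy)-4-methylcyclohex-4-ene-1-carboxylate | CC1(C)O[C@@H]2[C@H](O1)C(C)=CC[C@H]2C(=O)O[Si](C)(C)C | intermediate
17 | (1R,2S,3R)-2,3-(isopropylidenedioxy)-4-methylcyclohex-4-ene-1-carboxylic acid; carboxyl trans to C2–O | CC1(C)O[C@@H]2[C@H](O1)C(C)=CC[C@H]2C(=O)O | intermediate
18 | N,O-dimethylhydroxylamine hydrochloride | CNOC.Cl | starting material
19 | acyl imidazole of 17 | CC1(C)O[C@@H]2[C@H](O1)C(C)=CC[C@H]2C(=O)n1ccnc1 | intermediate
20 | (1R,2S,3R)-N-methoxy-N-methyl-2,3-(isopropylidenedioxy)-4-methylcyclohex-4-ene-1-carboxamide | CC1(C)O[C@@H]2[C@H](O1)C(C)=CC[C@H]2C(=O)N(C)OC | intermediate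
21 | chloroiodomethane | ClCI | starting material
22 | chloromethyllithium | [Li]CCl | intermediate
23 | lithium alkoxide of the N-methoxy-N-methyl hemiaminal from 20 and 22 (tetrahedral adduct) | CC1(C)O[C@@H]2[C@H](O1)C(C)=CC[C@H]2C(O[Li])(CCl)N(C)OC | intermediate
24 | 2-chloro-1-[(1R,2S,3R)-2,3-(isopropylidenedioxy)-4-methylcyclohex-4-en-1-yl]ethan-1-one | CC1(C)O[C@@H]2[C@H](O1)C(C)=CC[C@H]2C(=O)CCl | intermediate
25 | 1,3-dithiane | C1CSCSC1 | starting material
26 | 1-bromo-3-methylbut-2-ene (prenyl bromide) | CC(C)=CCBr | starting material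
27 | 2-lithio-1,3-dithiane | [Li]C1SCCCS1 | intermediate
28 | 2-(3-methylbut-2-en-1-yl)-1,3-dithiane | CC(C)=CCC1SCCCS1 | intermediate
29 | 2-lithio-2-(3-methylbut-2-en-1-yl)-1,3-dithiane | [Li]C1(CC=C(C)C)SCCCS1 | intermediate
30 | (1S)-2-chloro-1-[(1R,2S,3R)-2,3-(isopropylidenedioxy)-4-methylcyclohex-4-en-1-yl]-1-[2-(3-methylbut-2-en-1-yl)-1,3-dithian-2-yl]ethan-1-ol (C7 carbinol, C14 = CH2Cl) | CC1(C)O[C@@H]2[C@H](O1)C(C)=CC[C@H]2[C@@](O)(CCl)C2(CC=C(C)C)SCCCS2 | intermediate
31 | (1S)-2-chloro-1-[(1R,2S,3R)-2,3-dihydroxy-4-methylcyclohex-4-en-1-yl]-1-[2-(3-methylbut-2-en-1-yl)-1,3-dithian-2-yl]ethan-1-ol | O[C@@H]1[C@H](O)C(C)=CC[C@H]1[C@@](O)(CCl)C1(CC=C(C)C)SCCCS1 | intermediate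
32 | (5R,6S)-5-[(1S)-2-chloro-1-hydroxy-1-[2-(3-methylbut-2-en-1-yl)-1,3-dithian-2-yl]ethyl]-6-hydroxy-2-methylcyclohex-2-en-1-one | O[C@@H]1C(=O)C(C)=CC[C@H]1[C@@](O)(CCl)C1(CC=C(C)C)SCCCS1 | intermediate
33 | 3-methylbutanoic (isovaleric) anhydride | CC(C)CC(=O)OC(=O)CC(C)C | starting material
34 | (1S,6R)-6-[(1S)-2-chloro-1-hydroxy-1-[2-(3-methylbut-2-en-1-yl)-1,3-dithian-2-yl]ethyl]-3-methyl-2-oxocyclohex-3-en-1-yl 3-methylbutanoate | CC(C)CC(=O)O[C@@H]1C(=O)C(C)=CC[C@H]1[C@@](O)(CCl)C1(CC=C(C)C)SCCCS1 | intermediate
35 | (1S,2S,6R)-6-[(1S)-2-chloro-1-hydroxy-1-[2-(3-methylbut-2-en-1-yl)-1,3-dithian-2-yl]ethyl]-2-hydroxy-3-methylcyclohex-3-en-1-yl 3-methylbutanoate; C3–OH on the top face | CC(C)CC(=O)O[C@@H]1[C@@H](O)C(C)=CC[C@H]1[C@@](O)(CCl)C1(CC=C(C)C)SCCCS1 | intermediate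
36 | (1S,2S,6R)-6-[(2S)-1-chloro-2-hydroxy-6-methyl-3-oxohept-5-en-2-yl]-2-hydroxy-3-methylcyclohex-3-en-1-yl 3-methylbutanoate | CC(C)CC(=O)O[C@@H]1[C@@H](O)C(C)=CC[C@H]1[C@@](O)(CCl)C(=O)CC=C(C)C | intermediate
37 | epoxy alcohol: 36 with the C4–C5 oxirane on the top face, syn to C3–OH and to the C1 side chain | CC(C)CC(=O)O[C@@H]1[C@@H](O)[C@@]2(C)O[C@H]2C[C@H]1[C@@](O)(CCl)C(=O)CC=C(C)C | intermediate
38 | epoxy ketone chlorohydrin, (1R,2S,4S,5S,7S): C3 ketone, C4–C5 oxirane, C7(OH)(CH2Cl), C8 prenyl ketone | CC(C)CC(=O)O[C@@H]1C(=O)[C@@]2(C)O[C@H]2C[C@H]1[C@@](O)(CCl)C(=O)CC=C(C)C | intermediate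
39 | bis-oxirane prenyl ketone, (1R,2S,4S,5S,7R): 38 with the C7–C14 oxirane closed | CC(C)CC(=O)O[C@@H]1C(=O)[C@@]2(C)O[C@H]2C[C@H]1[C@]1(C(=O)CC=C(C)C)CO1 | intermediate
40 | CNP0131119.1, (1R,2S,4S,5S,7R): C2 isovalerate, C3 ketone, 4,5- and 7,14-oxiranes, C8 ketone, (9E)-alkene, C11 hydroperoxide | CC(C)CC(=O)O[C@@H]1C(=O)[C@@]2(C)O[C@H]2C[C@H]1[C@]1(C(=O)/C=C/C(C)(C)OO)CO1 | target

**Step count**

Total: 21 steps (20 on the main line plus step 11 for dithiane 28). Longest linear sequence: 20 steps (steps 1–10 and 12–21).

**Steps most likely to fail**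

1. Step 8 (key step). The lithium enolate of 14 may lose the C2 alkoxide by β-elimination before it is silylated, or the ketene acetal may decompose because the boat transition state, with the dioxolane on the side of the migrating vinyl bridge, is slow. The fallback sets out from 14 and reshapes the precursor so that the β-oxygen cannot leave. Aqueous acetic acid would remove the acetonide to give the diol lactone F1. Excess LiN(iPr)2 would then form the enolate next to a C2 alkoxide (the β-hydroxy ester dianion variant of the Ireland–Claisen rearrangement), and TMSCl would silylate all three oxygens to the tris(trimethylsilyl) ketene acetal F2. Heating in toluene should rearrange F2 to the persilylated cyclohexene ester F3, and aqueous work-up would give the dihydroxy acid F4. Re-acetonisation of F4 with 2 and PPTS returns to the route at 17.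

2. Step 12. The basic, hindered dithianyl anion may deprotonate the α-chloro ketone or displace chloride, and facial selectivity at C7 may be low or reversed if a lithium chelate between the C7 carbonyl and the C2 acetonide oxygen competes with the Felkin–Anh path. The fallback sets out from Weinreb amide 20 and inverts the order of the two C7 bond formations. Acylation of lithiated dithiane 29 by 20 would give the acyl dithiane F5, which keeps the enolisable chloro ketone away from the carbanion. Chloromethyllithium (ICH2Cl, MeLi·LiBr, −78 °C, cold AcOH quench), if needed after precomplexation with MgBr2·OEt2, would then add to the C7 ketone of F5 and return to the route at chlorohydrin 30. For a given facial preference this order gives the opposite C7 configuration, so it is the remedy when the chelate face is the preferred one.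

3. Step 21. Singlet oxygen may instead abstract a hydrogen from a C11 methyl group and bond at C10, giving the secondary hydroperoxide with an isopropenyl end. The fallback sets out from 39 and replaces the pericyclic ene reaction by a radical-chain autoxidation with triplet oxygen (O2, catalytic N-hydroxyphthalimide, MeCN, rt). The weakest hydrogen, at C9 between the ketone and the alkene, is abstracted, the delocalised radical takes up O2 reversibly, and the conjugated tertiary peroxyl radical at C11 is the expected sink, as in the autoxidation of β,γ-unsaturated ketones to γ-hydroperoxy enones. It returns directly to 40 and makes no new compound (F0).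

Further compounds
F1 | step 8 | (3S,4S,5S)-2-deoxy-5-C-methyl-5-C-vinyl-D-erythro-pentono-1,5-lactone (diol lactone) | O[C@@H]1[C@H](O)[C@](C)(C=C)OC(=O)C1
F2 | step 8 | tris(trimethylsilyl) ketene acetal of F1 | C[Si](C)(C)O[C@@H]1[C@H](O[Si](C)(C)C)[C@](C)(C=C)OC(O[Si](C)(C)C)=C1
F3 | step 8 | trimethylsilyl (1R,2S,3R)-4-methyl-2,3-bis(trimethylsilyloxy)cyclohex-4-ene-1-carboxylate | C[Si](C)(C)O[C@@H]1[C@H](O[Si](C)(C)C)C(C)=CC[C@H]1C(=O)O[Si](C)(C)C
F4 | step 8 | (1R,2S,3R)-2,3-dihydroxy-4-methylcyclohex-4-ene-1-carboxylic acid | O[C@@H]1[C@H](O)C(C)=CC[C@H]1C(=O)O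
F5 | step 12 | [(1R,2S,3R)-2,3-(isopropylidenedioxy)-4-methylcyclohex-4-en-1-yl][2-(3-methylbut-2-en-1-yl)-1,3-dithian-2-yl]methanone | CC1(C)O[C@@H]2[C@H](O1)C(C)=CC[C@H]2C(=O)C2(CC=C(C)C)SCCCS2
F0 | step 21 | none | none
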